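Ring numbering: C1 (CH3), C2 (Br), C3 (OH), C4 (OH), C5 (Br), C6 (Br). Behind the two O-methyl ethers that mask the catechol, the retrosynthesis cuts the ring bonds C1-C2 and C5-C6.
Enabling feature: the benzene ring is fully substituted. Its C2-C3-C4-C5 segment reads Br, O, O, Br in both directions, and C6-C1 carries Br and CH3. A symmetric four-carbon diene and an unsymmetric two-carbon alkyne can therefore combine in only one substitution pattern.
Forward: purchased 3,4-dimethoxythiophene supplies C2-C5. It is brominated at both alpha carbons and oxidised at sulfur to a non-aromatic 1,1-dioxide. The C6-C1 unit, 1-bromopropyne, is made from its C-silyl derivative.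
Ring order: the heterocycle only lends its four carbons. The benzene ring, the sole ring of the target, closes in a (4+2) cycloaddition, the sulfur bridge departs as SO2, and BBr3 then frees the catechol.
Stereochemistry: no stereocentre reaches the target. The two bridgehead centres of the transient cycloadduct form as a racemate, are tied to each other by the bridge, and are erased on aromatisation.

Key step: step 4

Assumption: 8 is drawn as its (1S,4S) enantiomer but is expected as the racemate. Compound 7 is volatile and hazardous when neat, so it is handled only as a dilute, assayed toluene solution and never concentrated.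

Step 1
Reactants: 1 3,4-dimethoxythiophene
Product: 3 2,5-dibromo-3,4-dimethoxythiophene, via 2-bromo-3,4-dimethoxythiophene 2 (not isolated)
Conditions: NBS (2.05 equiv), DMF, -10 to 0 °C, dark, 2 h; aq NaHCO3 work-up, product kept cold and used the same day
Reagents that add atoms: N-bromosuccinimide (NBS), O=C1CCC(=O)N1Br
Why: Electrophilic aromatic substitution, in which the two alpha positions are the only ring C-H sites and each is activated by sulfur and by the neighbouring methoxy group, so two equivalents of NBS should stop at the dibromide, which is kept cold, dark and acid-free because such dihalides tend to self-condense on storage.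

Step 2
Reactants: 3 2,5-dibromo-3,4-dimethoxythiophene
Product: 5 2,5-dibromo-3,4-dimethoxythiophene 1,1-dioxide, via thiophene 1-oxide 4 (not isolated)
Conditions: HOF·MeCN (3 equiv; freshly made from 10% F2/N2 and MeCN-H2O 9:1, -15 °C), CH2Cl2, -15 to 0 °C, 15 min; aq NaHCO3
Reagents that add atoms: hypofluorous acid (used as its acetonitrile complex), OF
Why: Oxidation of a thiophene at sulfur by an electrophilic oxygen-transfer reagent, where HOF·MeCN delivers both oxygens within minutes below 0 °C so that the dimerisation-prone monoxide 4 cannot build up and the fragile dibromide has little time to self-condense, while the double bonds of 5, now brominated beta-alkoxy vinyl sulfones, are too electron-poor to be epoxidised.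

Step 3
Reactants: 6 1-(trimethylsilyl)propyne
Product: 7 1-bromopropyne
Conditions: NBS (1.05 equiv), AgNO3 (10 mol %), acetone, rt, dark, 2 h; then H2O/toluene partition, H2O washes, MgSO4, solution assayed and stored at -20 °C under Ar
Reagents that add atoms: N-bromosuccinimide (NBS), O=C1CCC(=O)N1Br
Why: Silver-catalysed electrophilic bromodesilylation of an alkynylsilane, in which AgNO3 activates the C(sp)-Si bond toward the N-Br electrophile so that bromine replaces silicon without addition across the triple bond, and the water washes remove acetone and succinimide while the low-boiling product stays in toluene.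

Step 4
Reactants: 5 2,5-dibromo-3,4-dimethoxythiophene 1,1-dioxide; 7 1-bromopropyne
Product: 9 1,2,4-tribromo-5,6-dimethoxy-3-methylbenzene, via sulfone-bridged cycloadduct 8 (not isolated)
Conditions: 7 (5 equiv, toluene solution), BHT (2 mol %), sealed pressure tube, Ar, 120 °C, 24-48 h
Reagents that add atoms: none
Why: Oxidation at sulfur has left 5 as a planar, non-aromatic diene locked s-cis, and its termini C2 and C5 bond to the alkyne carbons C1 and C6 of 7 in one concerted, suprafacial (4+2) cycloaddition (Diels-Alder reaction), so the six-membered carbocycle is closed by cycloaddition as the 7-thianorbornadiene dioxide 8. The strained bridge of 8 then leaves as SO2 in a thermally allowed cheletropic elimination, and aromatisation together with loss of a gas makes the sequence irreversible. The closest known reaction type is the benzannulation of halogenated thiophene 1,1-dioxides with alkynes by Diels-Alder addition and spontaneous SO2 extrusion; here the sulfone and the two bromines keep the diene LUMO low while the methoxy groups raise its HOMO, so the electronically unbiased bromoalkyne can be engaged from either frontier-orbital side at the price of heating. The two bridgehead carbons of 8 are the only stereocentres formed: their relative configuration is imposed by the one-atom sulfur bridge, the two faces of 5 are equivalent so the racemate results, and both centres become planar again on SO2 loss. No regiocontrol is needed, because 5 is symmetric about the midpoint of C3-C4 and both alkyne orientations lead to the same arene. The selectivity that is needed, cross-cycloaddition rather than self-dimerisation of the diene, is secured by the bromine atoms on both diene termini, the full substitution of the diene and the excess of 7.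

Step 5
Reactants: 9 1,2,4-tribromo-5,6-dimethoxy-3-methylbenzene
Product: 11 3,4,6-tribromo-5-methylbenzene-1,2-diol, via cyclic bromoboronate 10 (not isolated)
Conditions: BBr3 (3 equiv), CH2Cl2, -78 °C to rt, 4 h; H2O, 0 °C, neutral to acidic work-up under Ar
Reagents that add atoms: none
Why: Lewis-acid cleavage of aryl methyl ethers with BBr3, in which boron binds the flanked, twisted methoxy oxygens, bromide removes each methyl group by SN2 attack, the catechol is held as the cyclic boronate 10 until water releases it, and the aryl bromides and the aryl methyl group are inert, base and air being avoided in the work-up to prevent oxidation to the quinone.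

Compound list
1 | 3,4-dimethoxythiophene | COc1cscc1OC | starting material
2 | 2-bromo-3,4-dimethoxythiophene (not isolated) | COc1csc(Br)c1OC | intermediate
3 | 2,5-dibromo-3,4-dimethoxythiophene | COc1c(Br)sc(Br)c1OC | intermediate
4 | 2,5-dibromo-3,4-dimethoxythiophene 1-oxide (not isolated) | COC1=C(Br)S(=O)C(Br)=C1OC | intermediate
5 | 2,5-dibromo-3,4-dimethoxythiophene 1,1-dioxide | COC1=C(Br)S(=O)(=O)C(Br)=C1OC | intermediate
6 | 1-(trimethylsilyl)propyne | CC#C[Si](C)(C)C | starting material
7 | 1-bromopropyne (toluene solution) | CC#CBr | intermediate
8 | rac-(1S,4S)-1,2,4-tribromo-5,6-dimethoxy-3-methyl-7-thiabicyclo[2.2.1]hepta-2,5-diene 7,7-dioxide (not isolated; one enantiomer drawn) | COC1=C(OC)[C@]2(Br)C(Br)=C(C)[C@@]1(Br)S2(=O)=O | intermediate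
9 | 1,2,4-tribromo-5,6-dimethoxy-3-methylbenzene | COc1c(Br)c(C)c(Br)c(Br)c1OC | intermediate
10 | 2,4,5,7-tetrabromo-6-methyl-1,3,2-benzodioxaborole (not isolated) | Cc1c(Br)c2OB(Br)Oc2c(Br)c1Br | intermediate
11 | 3,4,6-tribromo-5-methylbenzene-1,2-diol | Cc1c(Br)c(O)c(O)c(Br)c1Br | target

Total step count: 5. Longest linear sequence: 4 (steps 1, 2, 4, 5). Step 3 feeds the convergent branch.

Steps most likely to fail

Step 4. The cycloaddition may be too slow at any temperature the partners tolerate. Thermal breakdown of the diene and oligomerisation of the haloalkyne would then outpace ring closure. Fallback, from 5 back to 9: the alkyne is replaced by an electron-rich alkene that acts as a propyne equivalent, and the third bromine is added afterwards. Heating 5 with excess 2-methoxypropene (toluene, K2CO3, 60-80 °C) should give, by an inverse-electron-demand Diels-Alder reaction, 1,4-dibromo-2,3,5-trimethoxy-5-methyl-7-thiabicyclo[2.2.1]hept-2-ene 7,7-dioxide F1. This adduct loses SO2 to give 1,4-dibromo-2,3,5-trimethoxy-5-methylcyclohexa-1,3-diene F2. A trace of TsOH then eliminates methanol to give 1,4-dibromo-2,3-dimethoxy-5-methylbenzene F3. Its single aromatic C-H (C6, para to a methoxy group) is brominated with Br2 in AcOH in the dark, which leads to 9.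

Step 2. Oxygen transfer to the electron-rich ring carbons, followed by ring opening, may compete with oxidation at sulfur. So may acid-triggered self-condensation with loss of bromine. Fallback, from 1 back to 5: halogenation and oxidation are reversed in order, and silicon occupies the alpha positions in the meantime. Lithiation and silylation of 1 at both alpha carbons (n-BuLi, TMEDA, THF, then TMSCl, repeated in the same flask) should give 3,4-dimethoxy-2,5-bis(trimethylsilyl)thiophene F4. This compound has no labile C-Br bond and is shielded at its alpha carbons. The milder, buffered peracid mCPBA (NaHCO3, CH2Cl2) should oxidise it to 3,4-dimethoxy-2,5-bis(trimethylsilyl)thiophene 1,1-dioxide F5. Double ipso-bromodesilylation of the two vinylsilane units (Br2, AgBF4, CH2Cl2, 0 °C), assisted by the beta-methoxy groups, then gives 5.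

Step 3. Too little clean dienophile may be left because of evaporative loss of the low-boiling product during work-up. Carry-over of acetone or active bromine into the cycloaddition and decay of the haloalkyne on storage would have the same effect. Fallback, from 6 (together with 5) back to 9: the haloalkyne is dispensed with, the robust silylalkyne itself serves as dienophile, and bromine replaces silicon on the arene. Heating 5 with excess 6 (xylene, sealed tube, 140-160 °C) should lead through 1,4-dibromo-5,6-dimethoxy-2-methyl-3-(trimethylsilyl)-7-thiabicyclo[2.2.1]hepta-2,5-diene 7,7-dioxide F6. Loss of SO2 then gives (2,5-dibromo-3,4-dimethoxy-6-methylphenyl)trimethylsilane F7. Ipso-bromodesilylation (Br2, CH2Cl2, 0 °C, dark, volatiles evaporated) is steered to the silicon-bearing carbon by the beta-silicon effect and the para methoxy group, and it gives 9.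

Further compounds
F1 | step 4 | 1,4-dibromo-2,3,5-trimethoxy-5-methyl-7-thiabicyclo[2.2.1]hept-2-ene 7,7-dioxide (racemic, endo/exo mixture at C5) | COC1=C(OC)[C@]2(Br)C(C)(OC)C[C@@]1(Br)S2(=O)=O
F2 | step 4 | 1,4-dibromo-2,3,5-trimethoxy-5-methylcyclohexa-1,3-diene (racemic) | COC1=C(Br)CC(C)(OC)C(Br)=C1OC
F3 | step 4 | 1,4-dibromo-2,3-dimethoxy-5-methylbenzene | COc1c(Br)cc(C)c(Br)c1OC
F4 | step 2 | 3,4-dimethoxy-2,5-bis(trimethylsilyl)thiophene | COc1c([Si](C)(C)C)sc([Si](C)(C)C)c1OC
F5 | step 2 | 3,4-dimethoxy-2,5-bis(trimethylsilyl)thiophene 1,1-dioxide | COC1=C([Si](C)(C)C)S(=O)(=O)C([Si](C)(C)C)=C1OC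
F6 | step 3 | 1,4-dibromo-5,6-dimethoxy-2-methyl-3-(trimethylsilyl)-7-thiabicyclo[2.2.1]hepta-2,5-diene 7,7-dioxide (racemic, one enantiomer drawn) | COC1=C(OC)[C@]2(Br)C([Si](C)(C)C)=C(C)[C@@]1(Br)S2(=O)=O
F7 | step 3 | (2,5-dibromo-3,4-dimethoxy-6-methylphenyl)trimethylsilane | COc1c(Br)c(C)c([Si](C)(C)C)c(Br)c1OC
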